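Ring A of half A carries the oxygen-bearing C8 and C1 on either side of the fusion carbon C8a, a latent 1,3-dicarbonyl. Ring A is therefore cut at C5–C4a and C8–C8a. In step 11 the γ-carbon (C5) of an ester dienolate adds to the β-carbon (C4a) of (R)-cryptone and the resulting C8a enolate acylates on the ester carbon (C8), closing ring A in one operation. The precursor is methyl 2-aryl-3-methylbut-2-enoate whose α-aryl group is the complete half B methyl ether, bonded through C5', so the hindered C7–C5' bond is never made by coupling. Cryptone supplies C4 with its isopropyl group; C1 and C1' are set by methyl addition to o-quinone methides.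

Key step: step 11

Remarks on the chemistry:
- Locants in the steps follow the calamenene numbering of each half (C1 CH3, C4 isopropyl, C6 aryl CH3, C8 oxygen; half B primed). Systematic names in the compound list use their own numbering.
- Ar = (5S,8R)-4-methoxy-2,5-dimethyl-8-(propan-2-yl)-5,6,7,8-tetrahydronaphthalen-1-yl, that is the half B methyl ether bonded through C5'.
- Assumption: the target structure defines no configuration for the hindered C7–C5' axis, so none is controlled and compounds 18 to 28 are taken as mixtures of rotamers about it.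

Step 1
Reactants: 1 3-methylbutanal; 2 methyl vinyl ketone
Product: 4 (R)-cryptone, via keto aldehyde 3 (not isolated)
Conditions: (R)-2-[methoxy(diphenyl)methyl]pyrrolidine (5 mol %), ethyl 3,4-dihydroxybenzoate (20 mol %), neat, 4 °C; then LiOH (10 mol %), i-PrOH, rt
Reagents that add atoms: none
Why: Enamine-catalysed Michael addition of 1 to 2 followed by base-catalysed intramolecular aldol condensation (organocatalytic Robinson-type annulation); the stereocentre is set in the Michael step, where the methoxydiphenylmethyl group of the R catalyst shields one face of the (E)-enamine so that the 2R aldehyde should form, and this centre becomes C4 of (R)-cryptone.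

Step 2
Reactants: 5 methyl 3-methylbut-2-enoate; 4 (R)-cryptone
Product: 8 enolized bicyclic diketone of half B, via lithium dienolate 6 (not isolated), via Michael adduct enolate 7 (not isolated)
Conditions: LDA (1.1 equiv), THF, −78 °C; then 4, −78 °C to rt; 1 M HCl
Reagents that add atoms: none
Why: Michael–Claisen annulation of an ester dienolate with a cyclohexenone: the γ-carbon of 6 (future C5') adds to the β-carbon of 4 anti to the isopropyl group (C4a' trans to C4', a centre removed in step 3), and the C8a' enolate of 7 then acylates on the ester carbon in a 6-exo-trig Claisen closure made irreversible by formation of the diketonate.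

Step 3
Reactants: 8 enolized bicyclic diketone of half B
Product: 9 (4'R)-8'-hydroxy-4'-isopropyl-6'-methyl-1'-tetralone
Conditions: DDQ (1.05 equiv), 1,4-dioxane, rt
Reagents that add atoms: none
Why: DDQ dehydrogenation across C4a'–C5' of the enolized cyclohexadienone is driven by aromatization to the hydrogen-bonded 8'-hydroxy-1'-tetralone, and the C4' stereocentre is not touched.

Step 4
Reactants: 9 (4'R)-8'-hydroxy-4'-isopropyl-6'-methyl-1'-tetralone
Product: 10 8'-O-Boc tetralone
Conditions: Boc2O, i-Pr2NEt, DMAP (10 mol %), CH2Cl2, rt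
Reagents that add atoms: di-tert-butyl dicarbonate, CC(C)(C)OC(=O)OC(=O)OC(C)(C)C
Why: DMAP-catalysed acylation of the phenol with Boc2O gives the aryl tert-butyl carbonate, which is inert to borane and later serves as the leaving-group precursor for the o-quinone methide.

Step 5
Reactants: 10 8'-O-Boc tetralone
Product: 11 8'-O-Boc 1'-tetralol (both C1' epimers)
Conditions: BH3·THF, THF, 0 °C to rt; then MeOH
Reagents that add atoms: none
Why: Borane reduction of the aryl ketone proceeds through a borate ester and never forms a free alkoxide, so the neighbouring O-Boc group should neither migrate nor be lost; both C1' epimers serve, because C1' becomes trigonal again in step 6.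

Step 6
Reactants: 11 8'-O-Boc 1'-tetralol
Product: 13 (1'S,4'R)-8'-hydroxycalamenene, via o-quinone methide 12 (not isolated)
Conditions: MeMgCl (3 equiv), THF, −78 °C to rt; aq. NH4Cl
Reagents that add atoms: methylmagnesium chloride, C[Mg]Cl
Why: The first MeMgCl deprotonates the alcohol, the Boc group migrates to the benzylic oxygen and tert-butyl carbonate is expelled by the phenoxide to give o-quinone methide 12, to which MeMgCl adds 1,4 (o-quinone methide route from O-Boc salicyl alcohols); C1' is set under substrate control, since the C4' isopropyl group lies pseudoaxial to avoid the peri C5'–H and the methyl group should enter along the pseudoaxial trajectory on the opposite face, giving the 1',4'-trans (1'S) isomer.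

Step 7
Reactants: 13 (1'S,4'R)-8'-hydroxycalamenene
Product: 14 (1'S,4'R)-8'-methoxycalamenene
Conditions: MeI, K2CO3, acetone, reflux
Reagents that add atoms: iodomethane, CI
Why: Williamson O-methylation of the phenoxide; the methyl ether withstands LDA, DDQ, borane and Grignard reagents and is removed only in step 16.

Step 8
Reactants: 14 (1'S,4'R)-8'-methoxycalamenene
Product: 15 5'-bromo-8'-methoxycalamenene
Conditions: NBS (1.0 equiv), MeCN, 0 °C to rt, dark
Reagents that add atoms: N-bromosuccinimide, O=C1CCC(=O)N1Br
Why: Electrophilic aromatic bromination with NBS in acetonitrile goes para to the methoxy group, so bromine should enter at C5' and not at C7', while polar conditions in the dark avoid benzylic bromination.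

Step 9
Reactants: 15 5'-bromo-8'-methoxycalamenene; 16 methyl 3-methyl-2-oxobutanoate
Product: 18 methyl 2-Ar-2-hydroxy-3-methylbutanoate (both carbinol epimers), via aryl Grignard 17 (not isolated)
Conditions: Mg, LiCl, THF, 50 °C; then 16, THF, −78 to 0 °C; aq. NH4Cl
Reagents that add atoms: none
Why: Magnesium insertion gives aryl Grignard 17, which adds to the ketone carbonyl of the α-keto ester (Grignard addition, the ketone being far more electrophilic than the ester) to give the tertiary α-hydroxy ester, whose carbinol epimers converge in step 10.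

Step 10
Reactants: 18 methyl 2-Ar-2-hydroxy-3-methylbutanoate
Product: 19 methyl 2-Ar-3-methylbut-2-enoate
Conditions: SOCl2, pyridine, CH2Cl2, 0 °C to reflux
Reagents that add atoms: none
Why: Dehydration of the tertiary benzylic alcohol through its chlorosulfite (SOCl2/pyridine elimination) can only remove the isopropyl methine hydrogen and so should give the tetrasubstituted α-aryl enoate.

Step 11
Reactants: 19 methyl 2-Ar-3-methylbut-2-enoate; 4 (R)-cryptone
Product: 22 enolized bicyclic diketone carrying Ar on C7, via lithium dienolate 20 (not isolated), via Michael adduct enolate 21 (not isolated)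
Conditions: LDA (1.2 equiv), THF–DMPU, −78 °C; then 4 (1.1 equiv), −78 °C to rt; 1 M HCl
Reagents that add atoms: none
Why: LDA removes a γ-hydrogen from an allylic methyl group of 19 to give lithium dienolate 20, whose γ-carbon (C5) adds in a vinylogous Michael reaction to the β-carbon (C4a) of 4; the cyclohexanone enolate 21 thus formed at C8a attacks the ester carbon C8, methoxide is expelled, and deprotonation of the new 1,3-diketone makes the sequence irreversible. The closest known reaction type is the Michael–Claisen annulation of ester dienolates and toluate anions with cyclohexenones. Ring A closes by a 6-exo-trig Claisen acylation (C8a onto C8, the ester C=O exocyclic to the forming ring). The one new stereocentre, C4a, is controlled by the C4 isopropyl group of 4, the dienolate adding to the enone face anti to it; as C4a becomes aromatic in step 12, this selectivity only matters for rate. The step needs γ- and not α-attack of the dienolate, which the substrate secures because C7 is fully substituted and shielded by the twisted, doubly ortho-substituted aryl group, so α- and 1,2-adducts are strained and reversible while only the γ-adduct can drain into the diketonate. The Claisen closure needs C5 cis to the ester on C6=C7, and the remaining γ-hydrogens should let the two alkene geometries interconvert under the basic conditions.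

Step 12
Reactants: 22 enolized bicyclic diketone carrying Ar on C7
Product: 23 (4R)-7-Ar-8-hydroxy-4-isopropyl-6-methyl-1-tetralone
Conditions: DDQ (1.05 equiv), 1,4-dioxane, rt
Reagents that add atoms: none
Why: DDQ dehydrogenation across C4a–C5 is driven by aromatization of ring A, and with one equivalent at room temperature the anisole ring and the benzylic C–H bonds of half B should not be attacked.

Step 13
Reactants: 23 (4R)-7-Ar-8-hydroxy-4-isopropyl-6-methyl-1-tetralone
Product: 24 8-O-Boc tetralone of the biaryl
Conditions: Boc2O, i-Pr2NEt, DMAP, CH2Cl2, 40 °C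
Reagents that add atoms: di-tert-butyl dicarbonate, CC(C)(C)OC(=O)OC(=O)OC(C)(C)C
Why: DMAP-catalysed Boc protection of the phenol as in step 4, with gentle warming to offset the flanking aryl group and the hydrogen bond to the C1 carbonyl.

Step 14
Reactants: 24 8-O-Boc tetralone of the biaryl
Product: 25 8-O-Boc 1-tetralol of the biaryl (both C1 epimers)
Conditions: BH3·THF, THF, 0 °C to rt; then MeOH
Reagents that add atoms: none
Why: Borane reduction of the aryl ketone through a borate ester as in step 5 leaves the carbonate and the methyl ether untouched, and the C1 configuration is irrelevant because C1 becomes trigonal again in step 15.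

Step 15
Reactants: 25 8-O-Boc 1-tetralol of the biaryl
Product: 27 8'-O-methyl ether of the target, via o-quinone methide 26 (not isolated)
Conditions: MeMgCl (3 equiv), THF, −78 °C to rt; aq. NH4Cl
Reagents that add atoms: methylmagnesium chloride, C[Mg]Cl
Why: Deprotonation, Boc migration and loss of tert-butyl carbonate give o-quinone methide 26, to which MeMgCl adds 1,4 as in step 6; C1 is set under substrate control by the pseudoaxial C4 isopropyl group, the methyl group entering pseudoaxially on the opposite face to give the 1,4-trans (1S) isomer.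

Step 16
Reactants: 27 8'-O-methyl ether of the target
Product: 28 target CNP0145304.1
Conditions: BBr3 (3 equiv), CH2Cl2, −78 to 0 °C; then H2O
Reagents that add atoms: none
Why: Lewis acid cleavage of the aryl methyl ether with BBr3 (bromide attacks the O-methyl group of the boron-complexed ether); the free phenol is carried as its borate and both are hydrolysed on work-up, with no effect on the four benzylic stereocentres.

Compound list
1 | 3-methylbutanal | CC(C)CC=O | starting material
2 | methyl vinyl ketone (but-3-en-2-one) | CC(=O)C=C | starting material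
3 | (2R)-5-oxo-2-(propan-2-yl)hexanal | O=C[C@@H](C(C)C)CCC(C)=O | intermediate
4 | (R)-cryptone, (4R)-4-(propan-2-yl)cyclohex-2-en-1-one | O=C1C=C[C@@H](C(C)C)CC1 | intermediate
5 | methyl 3-methylbut-2-enoate | COC(=O)C=C(C)C | starting material
6 | lithium 1-methoxy-3-methylbuta-1,3-dien-1-olate (dienolate of 5) | C=C(C)C=C(OC)O[Li] | intermediate
7 | methyl 4-[(1R,6R)-3-(lithiooxy)-6-(propan-2-yl)cyclohex-2-en-1-yl]-3-methylbut-2-enoate (side chain trans to isopropyl) | [Li]OC1=C[C@H](CC(C)=CC(=O)OC)[C@@H](C(C)C)CC1 | intermediate
8 | (4aR,5R)-8-hydroxy-3-methyl-5-(propan-2-yl)-4a,5,6,7-tetrahydronaphthalen-1(4H)-one | CC1=CC(=O)C2=C(O)CC[C@H](C(C)C)[C@H]2C1 | intermediate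
9 | (4R)-8-hydroxy-6-methyl-4-(propan-2-yl)-3,4-dihydronaphthalen-1(2H)-one | Cc1cc2c(c(O)c1)C(=O)CC[C@@H]2C(C)C | intermediate
10 | tert-butyl (5R)-3-methyl-8-oxo-5-(propan-2-yl)-5,6,7,8-tetrahydronaphthalen-1-yl carbonate | Cc1cc2c(c(OC(=O)OC(C)(C)C)c1)C(=O)CC[C@@H]2C(C)C | intermediate
11 | tert-butyl (5R)-8-hydroxy-3-methyl-5-(propan-2-yl)-5,6,7,8-tetrahydronaphthalen-1-yl carbonate (both C8 epimers) | Cc1cc2c(c(OC(=O)OC(C)(C)C)c1)C(O)CC[C@@H]2C(C)C | intermediate
12 | (5R)-3-methyl-5-(propan-2-yl)-6,7-dihydronaphthalen-1(5H)-one (o-quinone methide) | CC1=CC(=O)C2=CCC[C@H](C(C)C)C2=C1 | intermediate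
13 | (5R,8S)-3,8-dimethyl-5-(propan-2-yl)-5,6,7,8-tetrahydronaphthalen-1-ol, (1S,4R)-8-hydroxycalamenene, methyl and isopropyl trans | Cc1cc(O)c2c(c1)[C@@H](C(C)C)CC[C@@H]2C | intermediate
14 | (1S,4R)-8-methoxy-1,6-dimethyl-4-(propan-2-yl)-1,2,3,4-tetrahydronaphthalene | Cc1cc(OC)c2c(c1)[C@@H](C(C)C)CC[C@@H]2C | intermediate
15 | (1S,4R)-5-bromo-8-methoxy-1,6-dimethyl-4-(propan-2-yl)-1,2,3,4-tetrahydronaphthalene | Cc1cc(OC)c2c(c1Br)[C@@H](C(C)C)CC[C@@H]2C | intermediate
16 | methyl 3-methyl-2-oxobutanoate | COC(=O)C(=O)C(C)C | starting material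
17 | ArMgBr, bromo[(5S,8R)-4-methoxy-2,5-dimethyl-8-(propan-2-yl)-5,6,7,8-tetrahydronaphthalen-1-yl]magnesium | Cc1cc(OC)c2c(c1[Mg]Br)[C@@H](C(C)C)CC[C@@H]2C | intermediate
18 | methyl 2-Ar-2-hydroxy-3-methylbutanoate (both carbinol epimers) | COC(=O)C(O)(C(C)C)c1c(C)cc(OC)c2c1[C@@H](C(C)C)CC[C@@H]2C | intermediate
19 | methyl 2-Ar-3-methylbut-2-enoate | COC(=O)C(=C(C)C)c1c(C)cc(OC)c2c1[C@@H](C(C)C)CC[C@@H]2C | intermediate
20 | lithium 2-Ar-1-methoxy-3-methylbuta-1,3-dien-1-olate (dienolate of 19) | C=C(C)C(=C(OC)O[Li])c1c(C)cc(OC)c2c1[C@@H](C(C)C)CC[C@@H]2C | intermediate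
21 | methyl 2-Ar-4-[(1R,6R)-3-(lithiooxy)-6-(propan-2-yl)cyclohex-2-en-1-yl]-3-methylbut-2-enoate (side chain trans to isopropyl) | [Li]OC1=C[C@H](CC(C)=C(C(=O)OC)c2c(C)cc(OC)c3c2[C@@H](C(C)C)CC[C@@H]3C)[C@@H](C(C)C)CC1 | intermediate
22 | (4aR,5R)-2-Ar-8-hydroxy-3-methyl-5-(propan-2-yl)-4a,5,6,7-tetrahydronaphthalen-1(4H)-one | CC1=C(c3c(C)cc(OC)c4c3[C@@H](C(C)C)CC[C@@H]4C)C(=O)C2=C(O)CC[C@H](C(C)C)[C@H]2C1 | intermediate
23 | (4R)-7-Ar-8-hydroxy-6-methyl-4-(propan-2-yl)-3,4-dihydronaphthalen-1(2H)-one | Cc1cc2c(c(O)c1-c1c(C)cc(OC)c3c1[C@@H](C(C)C)CC[C@@H]3C)C(=O)CC[C@@H]2C(C)C | intermediate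
24 | tert-butyl (5R)-2-Ar-3-methyl-8-oxo-5-(propan-2-yl)-5,6,7,8-tetrahydronaphthalen-1-yl carbonate | Cc1cc2c(c(OC(=O)OC(C)(C)C)c1-c1c(C)cc(OC)c3c1[C@@H](C(C)C)CC[C@@H]3C)C(=O)CC[C@@H]2C(C)C | intermediate
25 | tert-butyl (5R)-2-Ar-8-hydroxy-3-methyl-5-(propan-2-yl)-5,6,7,8-tetrahydronaphthalen-1-yl carbonate (both C8 epimers) | Cc1cc2c(c(OC(=O)OC(C)(C)C)c1-c1c(C)cc(OC)c3c1[C@@H](C(C)C)CC[C@@H]3C)C(O)CC[C@@H]2C(C)C | intermediate
26 | (5R)-2-Ar-3-methyl-5-(propan-2-yl)-6,7-dihydronaphthalen-1(5H)-one (o-quinone methide) | CC1=C(c3c(C)cc(OC)c4c3[C@@H](C(C)C)CC[C@@H]4C)C(=O)C2=CCC[C@H](C(C)C)C2=C1 | intermediate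
27 | (5R,8S)-2-Ar-3,8-dimethyl-5-(propan-2-yl)-5,6,7,8-tetrahydronaphthalen-1-ol (8'-O-methyl ether of the target) | Cc1cc2c(c(O)c1-c1c(C)cc(OC)c3c1[C@@H](C(C)C)CC[C@@H]3C)[C@@H](C)CC[C@@H]2C(C)C | intermediate
28 | (5R,8S)-2-[(5S,8R)-4-hydroxy-2,5-dimethyl-8-(propan-2-yl)-5,6,7,8-tetrahydronaphthalen-1-yl]-3,8-dimethyl-5-(propan-2-yl)-5,6,7,8-tetrahydronaphthalen-1-ol (CNP0145304.1) | Cc1cc2c(c(O)c1-c1c(C)cc(O)c3c1[C@@H](C(C)C)CC[C@@H]3C)[C@@H](C)CC[C@@H]2C(C)C | target

Total step count: 16.
Longest linear sequence: 16 steps (from 1 and 2 to 28; cryptone 4 from step 1 enters a second time in step 11).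

Steps most likely to fail

1. Step 11. The hindered dienolate may transfer a proton to cryptone or add through its α-carbon or in 1,2 fashion, or the Michael adduct may stall before the Claisen closure at the crowded ester. The fallback separates the two bond formations and sets out from 19. Deprotonation with LDA and silylation with Me3SiCl at −78 °C should give the trimethylsilyl ketene acetal F1. TiCl4-promoted vinylogous Mukaiyama–Michael addition of F1 to 4 in CH2Cl2 at −78 °C, a reaction that is γ-selective for silyl dienolates, should give after aqueous work-up the keto ester F2. NaOMe in MeOH then closes ring A by Claisen condensation, and the route is rejoined at 22.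

2. Step 15. The facial selectivity of the methyl addition to o-quinone methide 26 may be poor, or the o-quinone methide may tautomerize to the C1=C2 styrene before the Grignard reagent adds. Step 6 tests the same facial preference earlier, on half B. The fallback replaces substrate control by reagent control and sets out from 23. Excess MeMgBr should add to the C1 ketone to give the tertiary benzylic alcohol F3. Catalytic p-TsOH in toluene should dehydrate it to the 1-methyl-3,4-dihydronaphthalene F4. Asymmetric hydrogenation with [Ir(cod)(t-Bu-PHOX)][B(C6H3(CF3)2)4] and H2 in CH2Cl2, the catalyst antipode being chosen to deliver hydrogen to C1 on the face syn to the C4 isopropyl group, returns to the route at 27 and bypasses steps 13 to 15.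

3. Step 9. The hindered, basic aryl Grignard reagent may enolize the keto ester instead of adding to it, or magnesium insertion into the electron-rich bromide may be sluggish. The fallback forms the aryl–alkene bond by cross-coupling and sets out from 15. Grignard reagent 17 is transmetallated with ZnCl2 to the arylzinc chloride F5. Negishi coupling of F5 with commercial methyl 2-bromo-3-methylbut-2-enoate (Pd2(dba)3, SPhos, THF, 60 °C) should deliver 19 directly, so that 18 and step 10 are bypassed.

Further compounds
F1 | step 11 | 2-Ar-1-methoxy-3-methyl-1-(trimethylsilyloxy)buta-1,3-diene (silyl ketene acetal of 19) | C=C(C)C(=C(OC)O[Si](C)(C)C)c1c(C)cc(OC)c2c1[C@@H](C(C)C)CC[C@@H]2C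
F2 | step 11 | methyl 2-Ar-3-methyl-4-[(1S,2R)-5-oxo-2-(propan-2-yl)cyclohexyl]but-2-enoate | O=C1C[C@H](CC(C)=C(C(=O)OC)c2c(C)cc(OC)c3c2[C@@H](C(C)C)CC[C@@H]3C)[C@@H](C(C)C)CC1
F3 | step 15 | (4R)-7-Ar-1,6-dimethyl-4-(propan-2-yl)-1,2,3,4-tetrahydronaphthalene-1,8-diol (both C1 epimers) | Cc1cc2c(c(O)c1-c1c(C)cc(OC)c3c1[C@@H](C(C)C)CC[C@@H]3C)C(C)(O)CC[C@@H]2C(C)C
F4 | step 15 | (5R)-2-Ar-3,8-dimethyl-5-(propan-2-yl)-5,6-dihydronaphthalen-1-ol | Cc1cc2c(c(O)c1-c1c(C)cc(OC)c3c1[C@@H](C(C)C)CC[C@@H]3C)C(C)=CC[C@@H]2C(C)C
F5 | step 9 | ArZnCl, chloro[(5S,8R)-4-methoxy-2,5-dimethyl-8-(propan-2-yl)-5,6,7,8-tetrahydronaphthalen-1-yl]zinc | Cc1cc(OC)c2c(c1[Zn]Cl)[C@@H](C(C)C)CC[C@@H]2C
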